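**Retrosynthetic overview**

1. The lactol ring is opened at O2–C3 to a δ-keto acid (C1 carboxyl on C8a, ketone at C3). The ketone comes from a silyl-protected secondary alcohol, and the C3 hemiketal configuration follows C4 by equilibration.
2. Ring A (C4a, C5, C6, C7, C8, C8a) is cut at C4a–C5 and C8–C8a. Its C5 methyl, C6 methoxy, C7 hydrogen and C8 hydroxyl are the atoms of a 1,3-dimethoxy-1-silyloxypenta-1,3-diene. C8a (bearing the C1 carboxyl) and C4a (bearing the C4 side chain) are the two sp carbons of a 2-alkynoate. A [4+2] addition and loss of methanol give the benzene ring with its two oxygens already differentiated.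
3. The ynoate comes from a terminal alkyne by C-benzyloxycarbonylation. Its C4 stereocentre is set by SE2′ addition of the allenylzinc from (R)-but-3-yn-2-yl mesylate to the glycolaldehyde ester of the benzyl-protected ring-B acid. That acid is made from methyl 2,4-dihydroxy-3,6-dimethylbenzoate by C-methylation, benzylation and ester exchange.
4. Ring order: ring B is bought, ring A is formed by the benzannulation, and the lactol ring closes last during global hydrogenolysis.

Key step: step 13

Convention: ring A is the benzo ring of the isochromanone (isochromanone numbering C1–C8a); ring B is the 2,4-dihydroxy-3,5,6-trimethylbenzoyl ring.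

Remark on the chemistry: C3 is a hemiketal carbon that equilibrates through the open keto acid; the given (3R) configuration (3-OH axial and anti to the pseudoaxial 4-methyl) is assumed to be the thermodynamic one, so only C4 (S) has to be carried through the route.

**Route**

Step 1
Reactants: 1 methyl 2,4-dihydroxy-3,6-dimethylbenzoate
Product: 3 methyl 3-formyl-4,6-dihydroxy-2,5-dimethylbenzoate, via chloro(methoxy)methyl arene 2 (not isolated)
Conditions: Cl2CHOMe, TiCl4, CH2Cl2, −10 → 0 °C; then aq. HCl, 23 °C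
Reagents that add atoms: dichloromethyl methyl ether, ClC(Cl)OC; water, O
Why: Rieche formylation, in which the TiCl4-activated dichloromethyl methyl ether substitutes the only free ring position (ortho to the 4-hydroxyl) and hydrolysis of α-chloro ether 2 should release the aldehyde.

Step 2
Reactants: 3 methyl 3-formyl-4,6-dihydroxy-2,5-dimethylbenzoate
Product: 5 methyl 2,4-dihydroxy-3,5,6-trimethylbenzoate, via benzylic alcohol 4 (not isolated)
Conditions: H2 (3 atm), Pd/C, AcOH, HCl (cat.), 23 °C
Reagents that add atoms: none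
Why: Catalytic hydrogenation of a hydroxy-flanked benzaldehyde passes through benzylic alcohol 4, whose C–O bond is hydrogenolysed easily (quinone-methide-type activation by the neighbouring phenol) to the methyl group, while the ester and the ring are inert.

Step 3
Reactants: 5 methyl 2,4-dihydroxy-3,5,6-trimethylbenzoate
Product: 6 methyl 2,4-bis(benzyloxy)-3,5,6-trimethylbenzoate
Conditions: BnBr, K2CO3, Bu4NI (cat.), DMF, 60 °C
Reagents that add atoms: benzyl bromide, BrCc1ccccc1
Why: Williamson etherification of both phenoxides; the chelated 2-hydroxyl reacts more slowly but should go to completion in warm DMF with iodide catalysis, and the methyl ester is untouched.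

Step 4
Reactants: 6 methyl 2,4-bis(benzyloxy)-3,5,6-trimethylbenzoate
Product: 7 2,4-bis(benzyloxy)-3,5,6-trimethylbenzoic acid
Conditions: KOtBu, H2O, THF, 23 → 50 °C; then aq. HCl
Reagents that add atoms: water, O
Why: Ester hydrolysis with poorly solvated ("anhydrous") hydroxide generated from KOtBu and water, the method of choice for di-ortho-substituted (mesitoate-type) benzoates that resist aqueous saponification; benzyl aryl ethers are stable to base.

Step 5
Reactants: 7 2,4-bis(benzyloxy)-3,5,6-trimethylbenzoic acid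
Product: 8 prop-2-en-1-yl 2,4-bis(benzyloxy)-3,5,6-trimethylbenzoate
Conditions: allyl bromide, Cs2CO3, DMF, 23 °C
Reagents that add atoms: allyl bromide, C=CCBr
Why: SN2 O-alkylation of the carboxylate forms the ester bond at the unhindered allylic carbon and so avoids any addition to the shielded acyl carbon.

Step 6
Reactants: 8 prop-2-en-1-yl 2,4-bis(benzyloxy)-3,5,6-trimethylbenzoate
Product: 10 2-oxoethyl 2,4-bis(benzyloxy)-3,5,6-trimethylbenzoate, via diol 9 (not isolated)
Conditions: OsO4 (cat.), NaIO4, 2,6-lutidine, dioxane–H2O, 23 °C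
Reagents that add atoms: osmium tetroxide, O=[Os](=O)(=O)=O (catalytic oxygen carrier); sodium periodate, [Na+].[O-]I(=O)(=O)=O (terminal oxygen source)
Why: Lemieux–Johnson oxidation, in which OsO4 dihydroxylates the only alkene to diol 9 and periodate cleaves it in situ to the glycolaldehyde ester; benzyl ethers and the electron-rich arene are spared, which ozone would not guarantee.

Step 7
Reactants: 11 (R)-but-3-yn-2-ol
Product: 12 (R)-but-3-yn-2-yl methanesulfonate
Conditions: MsCl, Et3N, CH2Cl2, −78 → 0 °C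
Reagents that add atoms: methanesulfonyl chloride, CS(=O)(=O)Cl
Why: Mesylation takes place at oxygen, so no bond to the stereocentre is broken and the (R) configuration is retained.

Step 8
Reactants: 10 2-oxoethyl 2,4-bis(benzyloxy)-3,5,6-trimethylbenzoate; 12 (R)-but-3-yn-2-yl methanesulfonate
Product: 14 (2S,3S)-2-hydroxy-3-methylpent-4-yn-1-yl 2,4-bis(benzyloxy)-3,5,6-trimethylbenzoate, via allenylzinc 13 (not isolated)
Conditions: Pd(OAc)2 (cat.), PPh3 (cat.), Et2Zn, THF, −78 → −20 °C; then aq. NH4Cl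
Reagents that add atoms: none
Why: Marshall propargylation, in which zerovalent palladium displaces the mesylate in anti SN2′ fashion, transmetalation with Et2Zn gives the (P)-allenylzinc 13, and its SE2′ addition to the aldehyde through a cyclic six-membered transition state puts the new C–C bond on the face opposite the departed mesylate (net inversion, hence 3S at the methyl-bearing carbon) and gives the anti carbinol (2S); the carbinol configuration is of no later consequence because this carbon becomes the C3 ketone.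

Step 9
Reactants: 14 (2S,3S)-2-hydroxy-3-methylpent-4-yn-1-yl 2,4-bis(benzyloxy)-3,5,6-trimethylbenzoate
Product: 15 (2S,3S)-3-methyl-2-(triethylsilyloxy)pent-4-yn-1-yl 2,4-bis(benzyloxy)-3,5,6-trimethylbenzoate
Conditions: Et3SiOTf, 2,6-lutidine, CH2Cl2, −78 → 0 °C
Reagents that add atoms: triethylsilyl trifluoromethanesulfonate, CC[Si](CC)(CC)OS(=O)(=O)C(F)(F)F
Why: O-silylation of the secondary alcohol with a silyl triflate and a hindered pyridine base; the triethylsilyl group is chosen because it is smaller than a tert-butyldimethylsilyl group next to the reacting alkyne and can later be removed under buffered HF conditions.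

Step 10
Reactants: 15 (2S,3S)-3-methyl-2-(triethylsilyloxy)pent-4-yn-1-yl 2,4-bis(benzyloxy)-3,5,6-trimethylbenzoate
Product: 17 benzyl (4S,5S)-6-{[2,4-bis(benzyloxy)-3,5,6-trimethylbenzoyl]oxy}-4-methyl-5-(triethylsilyloxy)hex-2-ynoate, via lithium acetylide 16 (not isolated)
Conditions: LiN(SiMe3)2, THF, −78 °C; then ClCO2Bn, −78 → −40 °C
Reagents that add atoms: benzyl chloroformate, O=C(Cl)OCc1ccccc1
Why: Deprotonation of the terminal alkyne and C-acylation of lithium acetylide 16 with the chloroformate; the amide base does not attack the shielded benzoate and the tertiary propargylic C4–H is far less acidic than the alkyne C–H, so the stereocentre is untouched.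

Step 11
Reactants: 18 methyl 3-oxopentanoate
Product: 20 methyl (E)-3-methoxypent-2-enoate, via dimethyl ketal 19 (not isolated)
Conditions: HC(OMe)3, H2SO4 (cat.), MeOH, 23 °C; then distillation
Reagents that add atoms: trimethyl orthoformate, COC(OC)OC
Why: Acid-catalysed ketalisation of the ketone with the orthoester and loss of methanol from ketal 19 on distillation should give the conjugated β-methoxy enoate as its thermodynamically preferred E isomer.

Step 12
Reactants: 20 methyl (E)-3-methoxypent-2-enoate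
Product: 22 (3Z)-1,3-dimethoxy-1-(trimethylsilyloxy)penta-1,3-diene (C1=C2 geometry immaterial), via lithium dienolate 21 (not isolated)
Conditions: LiN(iPr)2, THF, −78 °C; then Me3SiCl, −78 → 23 °C; non-aqueous work-up, distillation
Reagents that add atoms: chlorotrimethylsilane, C[Si](C)(C)Cl
Why: Kinetic γ-deprotonation of the β-alkoxy enoate (vinylogous enolate formation) and O-silylation of dienolate 21 give the vinylketene silyl acetal, the γ-methyl being expected to turn away from the ester during deprotonation and so to end trans to C2 (3Z), the geometry that can reach the s-cis conformation.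

Step 13
Reactants: 17 benzyl (4S,5S)-6-{[2,4-bis(benzyloxy)-3,5,6-trimethylbenzoyl]oxy}-4-methyl-5-(triethylsilyloxy)hex-2-ynoate; 22 (3Z)-1,3-dimethoxy-1-(trimethylsilyloxy)penta-1,3-diene
Product: 25 benzyl 6-[(2S,3S)-4-{[2,4-bis(benzyloxy)-3,5,6-trimethylbenzoyl]oxy}-3-(triethylsilyloxy)butan-2-yl]-2-hydroxy-4-methoxy-5-methylbenzoate, via cyclohexadiene ketal 23 (not isolated), via aryl trimethylsilyl ether 24 (not isolated)
Conditions: 22 (4 equiv, in portions), PhMe, 120 °C, sealed tube; then aq. citric acid, THF, 0 °C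
Reagents that add atoms: none
Why: Diels–Alder benzannulation, in which the electron-rich 1,1,3-trioxygenated diene adds in a concerted but strongly asynchronous [4+2] fashion across the ynoate, its methyl-bearing terminus (largest HOMO coefficient) bonding to the ynoate β-carbon (future C4a–C5 bond) and its ketene-acetal carbon to the α-carbon (future C8–C8a bond), so that ring A is closed as a six-membered carbocycle by an intermolecular cycloaddition that forms both bonds. Cyclohexa-1,4-diene ketal 23 should then aromatise by 1,4-elimination of methanol (methoxide from the future C8, hydrogen from the future C5) to aryl silyl ether 24, which the mild acid work-up hydrolyses to the hydrogen-bonded C8 phenol, while the 3-methoxy group of the diene remains as the C6 methoxy. The closest known reaction type is the thermal cycloaddition–aromatisation of 1-alkoxy-1-silyloxy dienes (Brassard type) with 2-alkynoates to give 6-alkylsalicylates and resorcylates. No stereocentre is created, the two side-chain centres are spectators, and the propargylic C4–H is not removed because the medium contains no base. The step needs regioselectivity (hydroxyl ortho to the ester, methyl ortho to the side chain), which the matched polarisation of diene and ynoate secures. It also needs enough reactivity from a β-branched dienophile, which is addressed by excess diene, high concentration and the small triethylsilyl ether next to the alkyne.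

Step 14
Reactants: 25 benzyl 6-[(2S,3S)-4-{[2,4-bis(benzyloxy)-3,5,6-trimethylbenzoyl]oxy}-3-(triethylsilyloxy)butan-2-yl]-2-hydroxy-4-methoxy-5-methylbenzoate
Product: 26 benzyl 6-[(2S,3S)-4-{[2,4-bis(benzyloxy)-3,5,6-trimethylbenzoyl]oxy}-3-hydroxybutan-2-yl]-2-hydroxy-4-methoxy-5-methylbenzoate
Conditions: HF·pyridine, pyridine, THF, 0 °C
Reagents that add atoms: none
Why: Fluoride-induced Si–O cleavage with pyridine-buffered HF removes the triethylsilyl ether without generating an alkoxide, which should keep transesterification onto the neighbouring benzyl salicylate slow; benzyl ethers, both esters and C4 are unaffected.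

Step 15
Reactants: 26 benzyl 6-[(2S,3S)-4-{[2,4-bis(benzyloxy)-3,5,6-trimethylbenzoyl]oxy}-3-hydroxybutan-2-yl]-2-hydroxy-4-methoxy-5-methylbenzoate
Product: 27 benzyl 6-[(2S)-4-{[2,4-bis(benzyloxy)-3,5,6-trimethylbenzoyl]oxy}-3-oxobutan-2-yl]-2-hydroxy-4-methoxy-5-methylbenzoate
Conditions: Dess–Martin periodinane, NaHCO3, CH2Cl2, 0 → 23 °C
Reagents that add atoms: none
Why: Dess–Martin oxidation (ligand exchange at hypervalent iodine, then intramolecular α-hydrogen removal by acetate) converts the secondary alcohol into the ketone under buffered, essentially neutral conditions, so the now enolisable benzylic C4 centre is not exposed to base, and the chelated salicylate phenol is a poor partner for the reagent.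

Step 16
Reactants: 27 benzyl 6-[(2S)-4-{[2,4-bis(benzyloxy)-3,5,6-trimethylbenzoyl]oxy}-3-oxobutan-2-yl]-2-hydroxy-4-methoxy-5-methylbenzoate
Product: 29 [(3R,4S)-3,8-dihydroxy-6-methoxy-4,5-dimethyl-1-oxo-3,4-dihydro-1H-isochromen-3-yl]methyl 2,4-dihydroxy-3,5,6-trimethylbenzoate, via keto acid 28 (not isolated)
Conditions: H2 (1 atm), Pd/C, EtOAc, 23 °C
Reagents that add atoms: none
Why: Hydrogenolysis cleaves the benzyl ester and both benzyl aryl ethers without touching the ketone, and the freed C1 carboxylic acid adds reversibly to the C3 ketone (6-exo-trig hemiketalisation), so C3 should settle under thermodynamic control directed by C4 with the 3-hydroxyl axial (anomeric) and anti to the pseudoaxial 4-methyl that avoids the peri C5 methyl, which is the (3R,4S) lactol.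

**Compound list**

1 | methyl 2,4-dihydroxy-3,6-dimethylbenzoate | COC(=O)c1c(C)cc(O)c(C)c1O | starting material
2 | methyl 3-[chloro(methoxy)methyl]-4,6-dihydroxy-2,5-dimethylbenzoate (racemic, not isolated) | COC(=O)c1c(C)c(C(Cl)OC)c(O)c(C)c1O | intermediate
3 | methyl 3-formyl-4,6-dihydroxy-2,5-dimethylbenzoate | COC(=O)c1c(C)c(C=O)c(O)c(C)c1O | intermediate
4 | methyl 4,6-dihydroxy-3-(hydroxymethyl)-2,5-dimethylbenzoate (not isolated) | COC(=O)c1c(C)c(CO)c(O)c(C)c1O | intermediate
5 | methyl 2,4-dihydroxy-3,5,6-trimethylbenzoate | COC(=O)c1c(C)c(C)c(O)c(C)c1O | intermediate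
6 | methyl 2,4-bis(benzyloxy)-3,5,6-trimethylbenzoate | COC(=O)c1c(C)c(C)c(OCc2ccccc2)c(C)c1OCc1ccccc1 | intermediate
7 | 2,4-bis(benzyloxy)-3,5,6-trimethylbenzoic acid | OC(=O)c1c(C)c(C)c(OCc2ccccc2)c(C)c1OCc1ccccc1 | intermediate
8 | prop-2-en-1-yl 2,4-bis(benzyloxy)-3,5,6-trimethylbenzoate | C=CCOC(=O)c1c(C)c(C)c(OCc2ccccc2)c(C)c1OCc1ccccc1 | intermediate
9 | 2,3-dihydroxypropyl 2,4-bis(benzyloxy)-3,5,6-trimethylbenzoate (racemic, not isolated) | OCC(O)COC(=O)c1c(C)c(C)c(OCc2ccccc2)c(C)c1OCc1ccccc1 | intermediate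
10 | 2-oxoethyl 2,4-bis(benzyloxy)-3,5,6-trimethylbenzoate | O=CCOC(=O)c1c(C)c(C)c(OCc2ccccc2)c(C)c1OCc1ccccc1 | intermediate
11 | (R)-but-3-yn-2-ol | C#C[C@@H](C)O | starting material
12 | (R)-but-3-yn-2-yl methanesulfonate | C#C[C@@H](C)OS(C)(=O)=O | intermediate
13 | (P)-buta-1,2-dien-1-yl(ethyl)zinc, the (aS)-allenylzinc (not isolated) | CC[Zn][CH]=[C@@]=[CH]C | intermediate
14 | (2S,3S)-2-hydroxy-3-methylpent-4-yn-1-yl 2,4-bis(benzyloxy)-3,5,6-trimethylbenzoate | C#C[C@H](C)[C@H](O)COC(=O)c1c(C)c(C)c(OCc2ccccc2)c(C)c1OCc1ccccc1 | intermediate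
15 | (2S,3S)-3-methyl-2-(triethylsilyloxy)pent-4-yn-1-yl 2,4-bis(benzyloxy)-3,5,6-trimethylbenzoate | C#C[C@H](C)[C@H](O[Si](CC)(CC)CC)COC(=O)c1c(C)c(C)c(OCc2ccccc2)c(C)c1OCc1ccccc1 | intermediate
16 | lithium acetylide of 15 (not isolated) | [Li]C#C[C@H](C)[C@H](O[Si](CC)(CC)CC)COC(=O)c1c(C)c(C)c(OCc2ccccc2)c(C)c1OCc1ccccc1 | intermediate
17 | benzyl (4S,5S)-6-{[2,4-bis(benzyloxy)-3,5,6-trimethylbenzoyl]oxy}-4-methyl-5-(triethylsilyloxy)hex-2-ynoate | O=C(OCc1ccccc1)C#C[C@H](C)[C@H](O[Si](CC)(CC)CC)COC(=O)c1c(C)c(C)c(OCc2ccccc2)c(C)c1OCc1ccccc1 | intermediate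
18 | methyl 3-oxopentanoate | CCC(=O)CC(=O)OC | starting material
19 | methyl 3,3-dimethoxypentanoate (not isolated) | CCC(OC)(OC)CC(=O)OC | intermediate
20 | methyl (E)-3-methoxypent-2-enoate | CC/C(OC)=C\C(=O)OC | intermediate
21 | lithium (3Z)-1,3-dimethoxypenta-1,3-dien-1-olate (not isolated) | C/C=C(OC)/C=C(OC)O[Li] | intermediate
22 | (3Z)-1,3-dimethoxy-1-(trimethylsilyloxy)penta-1,3-diene | C/C=C(OC)/C=C(OC)O[Si](C)(C)C | intermediate
23 | benzyl 2-[(2S,3S)-4-{[2,4-bis(benzyloxy)-3,5,6-trimethylbenzoyl]oxy}-3-(triethylsilyloxy)butan-2-yl]-4,6-dimethoxy-3-methyl-6-(trimethylsilyloxy)cyclohexa-1,4-diene-1-carboxylate (ring sp3 centres as a mixture, not isolated) | COC1=CC(OC)(O[Si](C)(C)C)C(C(=O)OCc2ccccc2)=C(C1C)[C@H](C)[C@H](O[Si](CC)(CC)CC)COC(=O)c1c(C)c(C)c(OCc2ccccc2)c(C)c1OCc1ccccc1 | intermediate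
24 | benzyl 6-[(2S,3S)-4-{[2,4-bis(benzyloxy)-3,5,6-trimethylbenzoyl]oxy}-3-(triethylsilyloxy)butan-2-yl]-4-methoxy-5-methyl-2-(trimethylsilyloxy)benzoate (not isolated) | COc1cc(O[Si](C)(C)C)c(C(=O)OCc2ccccc2)c(c1C)[C@H](C)[C@H](O[Si](CC)(CC)CC)COC(=O)c1c(C)c(C)c(OCc2ccccc2)c(C)c1OCc1ccccc1 | intermediate
25 | benzyl 6-[(2S,3S)-4-{[2,4-bis(benzyloxy)-3,5,6-trimethylbenzoyl]oxy}-3-(triethylsilyloxy)butan-2-yl]-2-hydroxy-4-methoxy-5-methylbenzoate | COc1cc(O)c(C(=O)OCc2ccccc2)c(c1C)[C@H](C)[C@H](O[Si](CC)(CC)CC)COC(=O)c1c(C)c(C)c(OCc2ccccc2)c(C)c1OCc1ccccc1 | intermediate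
26 | benzyl 6-[(2S,3S)-4-{[2,4-bis(benzyloxy)-3,5,6-trimethylbenzoyl]oxy}-3-hydroxybutan-2-yl]-2-hydroxy-4-methoxy-5-methylbenzoate | COc1cc(O)c(C(=O)OCc2ccccc2)c(c1C)[C@H](C)[C@H](O)COC(=O)c1c(C)c(C)c(OCc2ccccc2)c(C)c1OCc1ccccc1 | intermediate
27 | benzyl 6-[(2S)-4-{[2,4-bis(benzyloxy)-3,5,6-trimethylbenzoyl]oxy}-3-oxobutan-2-yl]-2-hydroxy-4-methoxy-5-methylbenzoate | COc1cc(O)c(C(=O)OCc2ccccc2)c(c1C)[C@H](C)C(=O)COC(=O)c1c(C)c(C)c(OCc2ccccc2)c(C)c1OCc1ccccc1 | intermediate
28 | 6-[(2S)-4-[(2,4-dihydroxy-3,5,6-trimethylbenzoyl)oxy]-3-oxobutan-2-yl]-2-hydroxy-4-methoxy-5-methylbenzoic acid (not isolated) | COc1cc(O)c(C(=O)O)c(c1C)[C@H](C)C(=O)COC(=O)c1c(C)c(C)c(O)c(C)c1O | intermediate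
29 | [(3R,4S)-3,8-dihydroxy-6-methoxy-4,5-dimethyl-1-oxo-3,4-dihydro-1H-isochromen-3-yl]methyl 2,4-dihydroxy-3,5,6-trimethylbenzoate (CNP0157156.2) | COc1cc(O)c2c(c1C)[C@H](C)[C@](O)(COC(=O)c1c(C)c(C)c(O)c(C)c1O)OC2=O | target

**Step count**

Total: 16 steps. Longest linear sequence: 13 steps (steps 1–6, 8–10, 13–16).

**Steps most likely to fail**

1. Step 13 (cycloaddition–aromatisation). The β-branched, singly activated ynoate may add so slowly that thermal decay of the ketene-acetal diene (silyl migration, hydrolysis, oligomerisation) consumes it first. Aromatisation by loss of trimethylsilanol in place of methanol would also leave C8 as a methyl ether. The fallback sets out from 15 and returns at 25; it raises the dienophile to the aldehyde oxidation level, which lowers its LUMO far more than an ester does. Acetylide 16 (LiN(SiMe3)2, THF, −78 °C) is quenched with DMF and then aqueous KH2PO4 to give the ynal (2S,3S)-3-methyl-6-oxo-2-(triethylsilyloxy)hex-4-yn-1-yl 2,4-bis(benzyloxy)-3,5,6-trimethylbenzoate F1. F1 should add diene 22 in toluene between 0 and 40 °C with the same regiochemistry, and loss of methanol followed by mild acid hydrolysis should give the salicylaldehyde (2S,3S)-3-(2-formyl-3-hydroxy-5-methoxy-6-methylphenyl)-2-(triethylsilyloxy)butyl 2,4-bis(benzyloxy)-3,5,6-trimethylbenzoate F2. Lindgren–Pinnick oxidation (NaClO2, NaH2PO4, 2-methylbut-2-ene, t-BuOH–H2O) should convert F2 into 6-[(2S,3S)-4-{[2,4-bis(benzyloxy)-3,5,6-trimethylbenzoyl]oxy}-3-(triethylsilyloxy)butan-2-yl]-2-hydroxy-4-methoxy-5-methylbenzoic acid F3, and selective carboxylate alkylation (BnBr, KHCO3, DMF, 23 °C) returns 25.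

2. Step 14 (desilylation). The freed C3 hydroxyl may attack the neighbouring benzyl ester in a six-membered transesterification with loss of benzyl alcohol, giving a dihydroisocoumarin that can no longer be oxidised at C3. The fallback sets out from 15 and returns at 29; it carries the carboxyl as a tert-butyl ester, which resists transesterification, and ends with hydrogenolysis followed by acidolysis.
   - Acetylide 16 is trapped with di-tert-butyl dicarbonate to give tert-butyl (4S,5S)-6-{[2,4-bis(benzyloxy)-3,5,6-trimethylbenzoyl]oxy}-4-methyl-5-(triethylsilyloxy)hex-2-ynoate F4.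
   - Cycloaddition with 22 under the conditions of step 13 should give tert-butyl 6-[(2S,3S)-4-{[2,4-bis(benzyloxy)-3,5,6-trimethylbenzoyl]oxy}-3-(triethylsilyloxy)butan-2-yl]-2-hydroxy-4-methoxy-5-methylbenzoate F5.
   - HF·pyridine gives tert-butyl 6-[(2S,3S)-4-{[2,4-bis(benzyloxy)-3,5,6-trimethylbenzoyl]oxy}-3-hydroxybutan-2-yl]-2-hydroxy-4-methoxy-5-methylbenzoate F6.
   - Dess–Martin oxidation gives tert-butyl 6-[(2S)-4-{[2,4-bis(benzyloxy)-3,5,6-trimethylbenzoyl]oxy}-3-oxobutan-2-yl]-2-hydroxy-4-methoxy-5-methylbenzoate F7.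
   - Hydrogenolysis (H2, Pd/C, EtOAc) frees the ring-B phenols to give tert-butyl 6-[(2S)-4-[(2,4-dihydroxy-3,5,6-trimethylbenzoyl)oxy]-3-oxobutan-2-yl]-2-hydroxy-4-methoxy-5-methylbenzoate F8.
   - Brief treatment with CF3CO2H in CH2Cl2 at 0 °C cleaves the tert-butyl ester to keto acid 28, which closes to 29.

3. Step 8 (propargylation). Ethyl transfer from Et2Zn to the unhindered α-acyloxy aldehyde, and its hydration or self-condensation, may outpace formation of the allenylzinc. Slow trapping would also let the allenylmetal racemise and erode the C4 configuration. The fallback sets out from 12, with acid 7 held back as the later coupling partner, and returns at 15; it reverses the order of fragment union, so that the propargylation uses a well-behaved α-alkoxy aldehyde and the hindered ester is made afterwards by carboxylate SN2 chemistry. Steps 5 and 6 then fall away.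
   - Mesylate 12 and [(4-methoxybenzyl)oxy]acetaldehyde under the conditions of step 8 should give (2S,3S)-1-[(4-methoxybenzyl)oxy]-3-methylpent-4-yn-2-ol F9.
   - Et3SiOTf and 2,6-lutidine give triethyl({(2S,3S)-1-[(4-methoxybenzyl)oxy]-3-methylpent-4-yn-2-yl}oxy)silane F10.
   - DDQ in CH2Cl2 with pH 7 buffer removes the 4-methoxybenzyl group to give (2S,3S)-3-methyl-2-(triethylsilyloxy)pent-4-yn-1-ol F11.
   - Mitsunobu esterification of F11 with acid 7 (PPh3, diisopropyl azodicarboxylate, THF), in which the carboxylate attacks the activated primary carbon, returns 15.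

**Further compounds**

F1 | step 13 | (2S,3S)-3-methyl-6-oxo-2-(triethylsilyloxy)hex-4-yn-1-yl 2,4-bis(benzyloxy)-3,5,6-trimethylbenzoate | O=CC#C[C@H](C)[C@H](O[Si](CC)(CC)CC)COC(=O)c1c(C)c(C)c(OCc2ccccc2)c(C)c1OCc1ccccc1
F2 | step 13 | (2S,3S)-3-(2-formyl-3-hydroxy-5-methoxy-6-methylphenyl)-2-(triethylsilyloxy)butyl 2,4-bis(benzyloxy)-3,5,6-trimethylbenzoate | COc1cc(O)c(C=O)c(c1C)[C@H](C)[C@H](O[Si](CC)(CC)CC)COC(=O)c1c(C)c(C)c(OCc2ccccc2)c(C)c1OCc1ccccc1
F3 | step 13 | 6-[(2S,3S)-4-{[2,4-bis(benzyloxy)-3,5,6-trimethylbenzoyl]oxy}-3-(triethylsilyloxy)butan-2-yl]-2-hydroxy-4-methoxy-5-methylbenzoic acid | COc1cc(O)c(C(=O)O)c(c1C)[C@H](C)[C@H](O[Si](CC)(CC)CC)COC(=O)c1c(C)c(C)c(OCc2ccccc2)c(C)c1OCc1ccccc1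
F4 | step 14 | tert-butyl (4S,5S)-6-{[2,4-bis(benzyloxy)-3,5,6-trimethylbenzoyl]oxy}-4-methyl-5-(triethylsilyloxy)hex-2-ynoate | CC(C)(C)OC(=O)C#C[C@H](C)[C@H](O[Si](CC)(CC)CC)COC(=O)c1c(C)c(C)c(OCc2ccccc2)c(C)c1OCc1ccccc1
F5 | step 14 | tert-butyl 6-[(2S,3S)-4-{[2,4-bis(benzyloxy)-3,5,6-trimethylbenzoyl]oxy}-3-(triethylsilyloxy)butan-2-yl]-2-hydroxy-4-methoxy-5-methylbenzoate | COc1cc(O)c(C(=O)OC(C)(C)C)c(c1C)[C@H](C)[C@H](O[Si](CC)(CC)CC)COC(=O)c1c(C)c(C)c(OCc2ccccc2)c(C)c1OCc1ccccc1
F6 | step 14 | tert-butyl 6-[(2S,3S)-4-{[2,4-bis(benzyloxy)-3,5,6-trimethylbenzoyl]oxy}-3-hydroxybutan-2-yl]-2-hydroxy-4-methoxy-5-methylbenzoate | COc1cc(O)c(C(=O)OC(C)(C)C)c(c1C)[C@H](C)[C@H](O)COC(=O)c1c(C)c(C)c(OCc2ccccc2)c(C)c1OCc1ccccc1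
F7 | step 14 | tert-butyl 6-[(2S)-4-{[2,4-bis(benzyloxy)-3,5,6-trimethylbenzoyl]oxy}-3-oxobutan-2-yl]-2-hydroxy-4-methoxy-5-methylbenzoate | COc1cc(O)c(C(=O)OC(C)(C)C)c(c1C)[C@H](C)C(=O)COC(=O)c1c(C)c(C)c(OCc2ccccc2)c(C)c1OCc1ccccc1
F8 | step 14 | tert-butyl 6-[(2S)-4-[(2,4-dihydroxy-3,5,6-trimethylbenzoyl)oxy]-3-oxobutan-2-yl]-2-hydroxy-4-methoxy-5-methylbenzoate | COc1cc(O)c(C(=O)OC(C)(C)C)c(c1C)[C@H](C)C(=O)COC(=O)c1c(C)c(C)c(O)c(C)c1O
F9 | step 8 | (2S,3S)-1-[(4-methoxybenzyl)oxy]-3-methylpent-4-yn-2-ol | C#C[C@H](C)[C@H](O)COCc1ccc(OC)cc1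
F10 | step 8 | triethyl({(2S,3S)-1-[(4-methoxybenzyl)oxy]-3-methylpent-4-yn-2-yl}oxy)silane | C#C[C@H](C)[C@H](O[Si](CC)(CC)CC)COCc1ccc(OC)cc1
F11 | step 8 | (2S,3S)-3-methyl-2-(triethylsilyloxy)pent-4-yn-1-ol | C#C[C@H](C)[C@H](O[Si](CC)(CC)CC)CO
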